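**Retrosynthetic overview**

1. The target is the primary ester of a 6,7-dihydroxy iridoid δ-lactone with (1R,3aS,8aR)-1-methyl-7-(propan-2-yl)-1,2,3,3a,8,8a-hexahydroazulene-4-carboxylic acid. The last events are hydride reduction of a C7 ketone and, before it, release of the exocyclic C4=C11 alkene from a CH–CH2SePh cap.
2. Key disconnections are C7–C8 and C5–C9. The cis-fused bicycle is the tethered (3+2) adduct of an enal (C5=C6–C7HO) and a β-keto ester (C9–C8=O). This works because the C8 carbinol lies β to the lactone carbonyl C1 through C9 and 1,5 to C7 through C9–C5–C6, and because the lactone O2–C3 bond ties the keto ester to C4.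
3. One amine/carbene cascade on an open-chain keto ester enal closes the δ-lactone first (Michael addition, C5–C9) and the cyclopentane second (crossed benzoin, C7–C8).
4. The cascade precursor comes from a Suzuki-made dienol acetal, tert-butyl 4-chloroacetoacetate and the caesium salt of the acid (C10–O bond), then acetal hydrolysis and 1,6-addition of PhSeH to cap C11.
5. The acid comes from (R)-pulegone: Favorskii contraction gives the five-membered ring, hydrogenation of a tetrasubstituted cyclopentene gives the all-cis triad, and the seven-membered ring is closed last by alkylzinc/chloroenal coupling and intramolecular Horner–Wadsworth–Emmons olefination.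

Key step: step 16

Remark: the bicyclic core carries iridoid numbering (C1 lactone carbonyl, O2, C3, C4 with exocyclic C11, ring-fusion C5 and C9, C6, C7, C8, C10 on C8). Compounds 26 to 29 are carried as mixtures of the two C4 epimers, a centre that step 17 converts into the exocyclic alkene.

**Route**

Step 1
Reactants: 1 (R)-(+)-pulegone
Product: 3 methyl pulegenate, via pulegone dibromide 2 (not isolated)
Conditions: Br2, NaHCO3, Et2O, −10 °C; then NaOMe, MeOH, reflux
Reagents that add atoms: sodium methoxide, C[O-].[Na+]
Why: Bromine adds to the exocyclic enone double bond and methoxide then triggers a Favorskii rearrangement with loss of the tertiary bromide, which contracts the ring to the cyclopentane ester without touching the methyl-bearing centre (R, from pulegone).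

Step 2
Reactants: 3 methyl pulegenate
Product: 4 methyl (1S,5R)-5-methyl-2-oxocyclopentane-1-carboxylate
Conditions: O3, CH2Cl2/MeOH, −78 °C; then Me2S, −78 → 23 °C
Reagents that add atoms: ozone, [O-][O+]=O
Why: Ozonolysis cleaves the isopropylidene group to the ring ketone, and the labile ester-bearing centre of the β-keto ester settles trans to the methyl group before it is erased in step 3.

Step 3
Reactants: 4 methyl (1S,5R)-5-methyl-2-oxocyclopentane-1-carboxylate
Product: 5 enol triflate of 4
Conditions: NaH, THF, 0 °C; then PhNTf2, 0 → 23 °C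
Reagents that add atoms: N-phenylbis(trifluoromethanesulfonimide), O=S(=O)(N(c1ccccc1)S(=O)(=O)C(F)(F)F)C(F)(F)F
Why: O-Sulfonylation of the sodium enolate of the β-keto ester gives the enol triflate regiospecifically and leaves the methyl-bearing centre untouched.

Step 4
Reactants: 5 enol triflate of 4; 6 (2-tert-butoxy-2-oxoethyl)zinc bromide
Product: 7 cyclopentene diester
Conditions: Pd2(dba)3 (2.5 mol %), XPhos (10 mol %), THF, 45 °C
Reagents that add atoms: none
Why: Negishi cross-coupling (oxidative addition of zerovalent palladium to the vinyl triflate, transmetalation of the Reformatsky reagent, reductive elimination) runs without base, so the tetrasubstituted double bond should stay in place.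

Step 5
Reactants: 7 cyclopentene diester
Product: 8 all-cis cyclopentane diester
Conditions: H2 (60 bar), 5 % Rh/Al2O3, EtOAc, 23 °C
Reagents that add atoms: none
Why: Heterogeneous syn-hydrogenation of the tetrasubstituted enoate should occur from the face opposite the adjacent methyl group, so both new hydrogens enter cis to H-5 and the three substituents end all-cis (1R,2R).

Step 6
Reactants: 8 all-cis cyclopentane diester
Product: 10 phosphonate diester, via phosphonite ester 9 (not isolated)
Conditions: LiN(iPr)2 (2.2 equiv), THF, −78 °C; ClP(OEt)2, −78 → 0 °C; then 30 % H2O2, 0 °C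
Reagents that add atoms: diethyl chlorophosphite, CCOP(Cl)OCC; hydrogen peroxide, OO
Why: The unhindered CH2 of the tert-butyl acetate arm is deprotonated kinetically (the ring α-CH of the methyl ester is tertiary and flanked by two cis groups), the enolate is trapped on carbon by the chlorophosphite and the phosphonite is oxidised (ester enolate phosphonylation); the new side-chain centre is uncontrolled and disappears in step 10.

Step 7
Reactants: 10 phosphonate diester
Product: 11 phosphonate alcohol
Conditions: LiBH4, THF, 0 → 23 °C
Reagents that add atoms: none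
Why: LiBH4 reduces the methyl ester chemoselectively beside the hindered tert-butyl phosphonoacetate, which also removes the risk of epimerisation at the ring carbon that carried the ester.

Step 8
Reactants: 11 phosphonate alcohol
Product: 12 phosphonate iodide
Conditions: I2, PPh3, imidazole, CH2Cl2, 0 → 23 °C
Reagents that add atoms: iodine, II
Why: Appel-type iodination converts the primary alcohol by SN2 displacement of the alkoxyphosphonium ion.

Step 9
Reactants: 13 3-methylbutan-2-one
Product: 14 (2Z)-3-chloro-4-methylpent-2-enal
Conditions: POCl3, DMF, 0 → 55 °C; then aq. NaOAc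
Reagents that add atoms: N,N-dimethylformamide, CN(C)C=O; phosphoryl chloride, O=P(Cl)(Cl)Cl; water, O
Why: Vilsmeier–Haack–Arnold chloroformylation can only proceed productively at the methyl group and should give mainly the Z isomer (chlorine cis to the formyl group), which is the geometry the seven-membered ring needs.

Step 10
Reactants: 12 phosphonate iodide; 14 (2Z)-3-chloro-4-methylpent-2-enal
Product: 17 tert-butyl hexahydroazulene-4-carboxylate, via alkylzinc iodide 15 (not isolated), via phosphonate enal 16 (not isolated)
Conditions: Zn dust (activated with BrCH2CH2Br and Me3SiCl), LiCl, THF, 30 °C; then 14, Pd(OAc)2 (3 mol %), SPhos (6 mol %), 23 °C; then LiCl, DBU, MeCN, 0.005 M, 23 °C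
Reagents that add atoms: none
Why: Zinc inserts into the primary C–I bond, the alkylzinc couples with the activated vinyl chloride with retention of geometry (Negishi coupling), and the phosphonate carbanion then condenses with the cis-disposed aldehyde in an intramolecular Horner–Wadsworth–Emmons reaction that closes the seven-membered ring as the conjugated dienoate without touching a ring stereocentre.

Step 11
Reactants: 17 tert-butyl hexahydroazulene-4-carboxylate
Product: 18 hexahydroazulene-4-carboxylic acid
Conditions: CF3CO2H/CH2Cl2 (1:4), 0 → 23 °C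
Reagents that add atoms: none
Why: Acid-mediated cleavage of the tert-butyl ester through the tert-butyl cation should leave the electron-poor dienoate intact.

Step 12
Reactants: 19 2-bromoprop-2-en-1-ol; 20 (E)-2-(3,3-diethoxyprop-1-en-1-yl)-4,4,5,5-tetramethyl-1,3,2-dioxaborolane
Product: 21 dienol acetal
Conditions: Pd(PPh3)4 (3 mol %), K2CO3, 1,4-dioxane/H2O, 70 °C
Reagents that add atoms: none
Why: Suzuki–Miyaura coupling of the vinyl bromide with the E-alkenylboronate proceeds with retention of the E geometry and tolerates the free alcohol and the acetal.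

Step 13
Reactants: 21 dienol acetal; 22 tert-butyl 4-chloro-3-oxobutanoate
Product: 23 chloro keto ester
Conditions: toluene, 110 °C, slow N2 stream
Reagents that add atoms: none
Why: Thermolysis of the tert-butyl β-keto ester releases (chloroacetyl)ketene, which the primary alcohol traps (transacetoacetylation) under neutral conditions that spare acetal and diene.

Step 14
Reactants: 18 hexahydroazulene-4-carboxylic acid; 23 chloro keto ester
Product: 24 acyloxy keto ester acetal
Conditions: Cs2CO3 (0.55 equiv), DMF, 23 °C; then 23, NaI (10 mol %), 23 °C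
Reagents that add atoms: none
Why: The caesium carboxylate displaces the α-chloro ketone chloride (SN2, iodide-assisted) and is too weak a base to enolise the β-keto ester to a harmful extent.

Step 15
Reactants: 24 acyloxy keto ester acetal
Product: 26 selenide-capped enal, via dienal 25 (not isolated)
Conditions: PPTS (10 mol %), acetone/H2O (10:1), 23 °C; then PhSeH (1.0 equiv), 0 °C, no amine base
Reagents that add atoms: water, O; benzeneselenol, [SeH]c1ccccc1
Why: Mild hydrolysis frees the dienal and the soft selenol adds to its unsubstituted δ-terminus C11 (1,6-hetero-Michael addition) with fast proton transfer, the reversible addition ending at the conjugated E-enal (any deconjugated isomer is equilibrated by the amine of step 16); C4 forms as both epimers and is removed in step 17.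

Step 16
Reactants: 26 selenide-capped enal
Product: 28 selenide keto lactone, via Michael adduct 27 (not isolated)
Conditions: (S)-α,α-diphenylprolinol trimethylsilyl ether (20 mol %), 2-(pentafluorophenyl)-6,7-dihydro-5H-pyrrolo[2,1-c][1,2,4]triazol-2-ium tetrafluoroborate (10 mol %), NaOAc (10 mol %), CHCl3, 23 °C
Reagents that add atoms: none
Why: The prolinol silyl ether condenses with the enal of 26 to an E-iminium ion whose one face is covered by the CPh2(OSiMe3) group, so the tethered β-keto ester enol carbon C9 adds to C5 from the open face in a 6-exo-trig Michael addition that closes the δ-lactone and sets C5 (4aR in ring numbering); hydrolysis gives aldehyde 27, which the triazolylidene converts into a Breslow intermediate that adds to ketone C8 in a 5-exo-trig crossed benzoin reaction, forming the C7–C8 bond and closing the cyclopentane. The closest known reaction is the secondary amine/N-heterocyclic carbene relay of enals and β-keto esters (Michael addition, then crossed benzoin) to α-hydroxycyclopentanones, used here in tethered form. C9 stays epimerisable in 27 and the benzoin step is reversible, so the cis ring fusion, the stable one for cyclopenta[c]pyran-1-ones, should be selected, and at C8 the larger CH2O-acyl arm should take the convex face, leaving the hydroxyl cis to the lactone carbonyl on C9, where it is hydrogen-bonded. The step needs attack at C5 only, a cis lactone fusion and a five-membered carbocycle: the PhSe cap makes C11 sp3 so that C5 is the sole electrophilic carbon, the ester tether makes the Michael step intramolecular and brings C1 and C4 to the same face, and the 1,5 relation of C7 and C8 allows only the five-ring benzoin. The fast benzoin closure also removes 27 before retro-Michael reaction can erode the C5 configuration.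

Step 17
Reactants: 28 selenide keto lactone
Product: 30 methylidene keto lactone, via selenoxide 29 (not isolated)
Conditions: mCPBA (1.05 equiv), CH2Cl2, −78 °C; then iPr2NH (3 equiv), −78 → 35 °C
Reagents that add atoms: none
Why: Selenium is oxidised chemoselectively and the selenoxide syn-elimination can only involve H-4, so both C4 epimers should converge on the exocyclic C4=C11 alkene while the amine scavenges the selenenic acid.

Step 18
Reactants: 30 methylidene keto lactone
Product: 31 nardostachysin
Conditions: NaBH4 (1.5 equiv), CeCl3·7H2O (1.2 equiv), MeOH/THF (3:1), −78 °C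
Reagents that add atoms: none
Why: Luche reduction touches only the ketone, and hydride should enter from the convex face, anti to the C8–O bond and away from the lactone ring that covers the concave face, so the new hydroxyl ends cis to the C8 hydroxyl (7S in iridoid numbering, 6S in ring numbering).

**Compound list**

1 | (R)-(+)-pulegone, (5R)-5-methyl-2-(propan-2-ylidene)cyclohexan-1-one | C[C@@H]1CCC(=C(C)C)C(=O)C1 | starting material
2 | pulegone dibromide, (5R)-2-bromo-2-(2-bromopropan-2-yl)-5-methylcyclohexan-1-one (both C2 epimers) | C[C@@H]1CCC(Br)(C(C)(C)Br)C(=O)C1 | intermediate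
3 | methyl pulegenate, methyl (5R)-5-methyl-2-(propan-2-ylidene)cyclopentane-1-carboxylate (both C1 epimers) | CC(C)=C1CC[C@@H](C)C1C(=O)OC | intermediate
4 | methyl (1S,5R)-5-methyl-2-oxocyclopentane-1-carboxylate (trans, C1 labile) | C[C@@H]1CCC(=O)[C@H]1C(=O)OC | intermediate
5 | methyl (5R)-5-methyl-2-{[(trifluoromethyl)sulfonyl]oxy}cyclopent-1-ene-1-carboxylate | C[C@@H]1CCC(OS(=O)(=O)C(F)(F)F)=C1C(=O)OC | intermediate
6 | (2-tert-butoxy-2-oxoethyl)zinc bromide | CC(C)(C)OC(=O)C[Zn]Br | starting material
7 | methyl (5R)-2-(2-tert-butoxy-2-oxoethyl)-5-methylcyclopent-1-ene-1-carboxylate | C[C@@H]1CCC(CC(=O)OC(C)(C)C)=C1C(=O)OC | intermediate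
8 | methyl (1R,2R,5R)-2-(2-tert-butoxy-2-oxoethyl)-5-methylcyclopentane-1-carboxylate (all-cis) | C[C@@H]1CC[C@H](CC(=O)OC(C)(C)C)[C@@H]1C(=O)OC | intermediate
9 | methyl (1R,2S,5R)-2-[2-tert-butoxy-1-(diethoxyphosphanyl)-2-oxoethyl]-5-methylcyclopentane-1-carboxylate (side-chain centre both configurations) | C[C@@H]1CC[C@H](C(P(OCC)OCC)C(=O)OC(C)(C)C)[C@@H]1C(=O)OC | intermediate
10 | methyl (1R,2S,5R)-2-[2-tert-butoxy-1-(diethoxyphosphoryl)-2-oxoethyl]-5-methylcyclopentane-1-carboxylate (side-chain centre both configurations) | C[C@@H]1CC[C@H](C(P(=O)(OCC)OCC)C(=O)OC(C)(C)C)[C@@H]1C(=O)OC | intermediate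
11 | tert-butyl (diethoxyphosphoryl)[(1S,2R,3R)-2-(hydroxymethyl)-3-methylcyclopentyl]acetate (all-cis ring) | C[C@@H]1CC[C@H](C(P(=O)(OCC)OCC)C(=O)OC(C)(C)C)[C@@H]1CO | intermediate
12 | tert-butyl (diethoxyphosphoryl)[(1S,2R,3R)-2-(iodomethyl)-3-methylcyclopentyl]acetate (all-cis ring) | C[C@@H]1CC[C@H](C(P(=O)(OCC)OCC)C(=O)OC(C)(C)C)[C@@H]1CI | intermediate
13 | 3-methylbutan-2-one | CC(C)C(C)=O | starting material
14 | (2Z)-3-chloro-4-methylpent-2-enal | CC(C)/C(Cl)=C/C=O | intermediate
15 | alkylzinc iodide of 12 (CH2I replaced by CH2ZnI, ring stereochemistry as in 12) | C[C@@H]1CC[C@H](C(P(=O)(OCC)OCC)C(=O)OC(C)(C)C)[C@@H]1C[Zn]I | intermediate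
16 | phosphonate enal: 12 with CH2I replaced by CH2–C(iPr)=CH–CHO (2E, ring CH2 cis to CHO) | C[C@@H]1CC[C@H](C(P(=O)(OCC)OCC)C(=O)OC(C)(C)C)[C@@H]1C/C(C(C)C)=C\C=O | intermediate
17 | tert-butyl (1R,3aS,8aR)-1-methyl-7-(propan-2-yl)-1,2,3,3a,8,8a-hexahydroazulene-4-carboxylate | CC(C)(C)OC(=O)C1=CC=C(C(C)C)C[C@@H]2[C@H](C)CC[C@H]12 | intermediate
18 | (1R,3aS,8aR)-1-methyl-7-(propan-2-yl)-1,2,3,3a,8,8a-hexahydroazulene-4-carboxylic acid | OC(=O)C1=CC=C(C(C)C)C[C@@H]2[C@H](C)CC[C@H]12 | intermediate
19 | 2-bromoprop-2-en-1-ol | OCC(Br)=C | starting material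
20 | (E)-2-(3,3-diethoxyprop-1-en-1-yl)-4,4,5,5-tetramethyl-1,3,2-dioxaborolane | CCOC(OCC)/C=C/B1OC(C)(C)C(C)(C)O1 | starting material
21 | (3E)-5,5-diethoxy-2-methylidenepent-3-en-1-ol | OCC(=C)/C=C/C(OCC)OCC | intermediate
22 | tert-butyl 4-chloro-3-oxobutanoate | ClCC(=O)CC(=O)OC(C)(C)C | starting material
23 | (3E)-5,5-diethoxy-2-methylidenepent-3-en-1-yl 4-chloro-3-oxobutanoate | ClCC(=O)CC(=O)OCC(=C)/C=C/C(OCC)OCC | intermediate
24 | 4-{[(3E)-5,5-diethoxy-2-methylidenepent-3-en-1-yl]oxy}-2,4-dioxobutyl (1R,3aS,8aR)-1-methyl-7-(propan-2-yl)-1,2,3,3a,8,8a-hexahydroazulene-4-carboxylate | CCOC(OCC)/C=C/C(=C)COC(=O)CC(=O)COC(=O)C1=CC=C(C(C)C)C[C@@H]2[C@H](C)CC[C@H]12 | intermediate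
25 | 4-{[(3E)-2-methylidene-5-oxopent-3-en-1-yl]oxy}-2,4-dioxobutyl ester of acid 18 (dienal) | O=C/C=C/C(=C)COC(=O)CC(=O)COC(=O)C1=CC=C(C(C)C)C[C@@H]2[C@H](C)CC[C@H]12 | intermediate
26 | 2,4-dioxo-4-({(3E)-5-oxo-2-[(phenylselanyl)methyl]pent-3-en-1-yl}oxy)butyl ester of acid 18 (both configurations at the selenomethyl-bearing carbon, C4) | O=C/C=C/C(C[Se]c1ccccc1)COC(=O)CC(=O)COC(=O)C1=CC=C(C(C)C)C[C@@H]2[C@H](C)CC[C@H]12 | intermediate
27 | Michael adduct: δ-lactone with C5 set as in the target (CH2CHO on C5), epimerisable C9 bearing the 2-(acyloxy)acetyl group, C4 both configurations | c1ccccc1[Se]CC1COC(=O)C(C(=O)COC(=O)C2=CC=C(C(C)C)C[C@@H]3[C@H](C)CC[C@H]23)[C@H]1CC=O | intermediate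
28 | [(4aR,7S,7aR)-7-hydroxy-1,6-dioxo-4-[(phenylselanyl)methyl]octahydrocyclopenta[c]pyran-7-yl]methyl ester of acid 18 (C4 both configurations) | c1ccccc1[Se]CC1COC(=O)[C@@H]2[C@H]1CC(=O)[C@@]2(O)COC(=O)C1=CC=C(C(C)C)C[C@@H]2[C@H](C)CC[C@H]12 | intermediate
29 | selenoxide of 28 (C4 and Se both configurations) | O=[Se](c1ccccc1)CC1COC(=O)[C@@H]2[C@H]1CC(=O)[C@@]2(O)COC(=O)C1=CC=C(C(C)C)C[C@@H]2[C@H](C)CC[C@H]12 | intermediate
30 | [(4aR,7S,7aR)-7-hydroxy-4-methylidene-1,6-dioxooctahydrocyclopenta[c]pyran-7-yl]methyl ester of acid 18 | C=C1COC(=O)[C@@H]2[C@H]1CC(=O)[C@@]2(O)COC(=O)C1=CC=C(C(C)C)C[C@@H]2[C@H](C)CC[C@H]12 | intermediate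
31 | nardostachysin, [(4aR,6S,7S,7aR)-6,7-dihydroxy-4-methylidene-1-oxooctahydrocyclopenta[c]pyran-7-yl]methyl (1R,3aS,8aR)-1-methyl-7-(propan-2-yl)-1,2,3,3a,8,8a-hexahydroazulene-4-carboxylate | C=C1COC(=O)[C@@H]2[C@H]1C[C@H](O)[C@@]2(O)COC(=O)C1=CC=C(C(C)C)C[C@@H]2[C@H](C)CC[C@H]12 | target

**Step count and risks**

Total step count: 18. Longest linear sequence: 15 (steps 1–8, 10, 11, 14–18).

Steps most likely to fail:

1. Step 16 (key cascade). What may go wrong: γ-deprotonation of the iminium ion of 26 to a dienamine that expels the allylic carboxylate (loss of the tether) or the selenolate; unequal behaviour of the two C4 epimers in the ring-closing Michael step; acetate-promoted ring closure without the amine, which would erode face control. Fallback, which leaves out the cap: starting from 24, the acetal is hydrolysed (PPTS, wet acetone) and dienal 25 is isolated. It has no γ-hydrogen and cannot form a dienamine. It is treated with the same amine/carbene pair, with the amine stage run first at −20 °C before acetate and the triazolium salt are added. The Michael adduct, the methylidene keto lactone aldehyde F1, should close directly to 30, so the route is rejoined at 30 and step 17 falls away. The cost is possible competing attack of C9 at the diene terminus C11.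

2. Step 10 (zinc insertion, coupling, olefination). What may go wrong: protonolysis of the alkylzinc by the acidic phosphonoacetate C–H before cross-coupling, or oligomerisation in place of the seven-ring olefination. Fallback, which closes the ring by metathesis and carries no acidic C–H: starting from 8, LiBH4 reduction should give the hydroxy ester F2, and I2/PPh3/imidazole the iodide F3. Zinc insertion and Pd-catalysed coupling with 14 should give the enal F4, and Ph3P=CH2 the diene F5. α-Methylenation of the tert-butyl ester (LiN(iPr)2, then Me2N=CH2 iodide; MeI; DBU) should give the acrylate F6. Ring-closing metathesis with the second-generation Hoveyda–Grubbs catalyst (toluene, 80 °C) then forms the C4=C5 bond (azulene numbering) and returns to the route at 17.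

3. Step 18 (ketone reduction). What may go wrong: poor facial selectivity, with hydride delivered from the concave face under guidance by the neighbouring tertiary hydroxyl, giving the trans-diol. Fallback, which replaces substrate control by catalyst control: asymmetric transfer hydrogenation of 30 with RuCl(p-cymene)(TsDPEN) of the ligand hand that delivers hydride to the Re face of the ketone carbon (HCO2H/Et3N, 23 °C) should lead from 30 directly to 31; α-hydroxy ketones are good substrates for this catalyst class, and no new compound is involved.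

Further compounds

F1 | step 16 | Michael adduct of dienal 25: 4-methylidene δ-lactone with CH2CHO on C5 (configured as in the target) and the 2-(acyloxy)acetyl group on epimerisable C9 | C=C1COC(=O)C(C(=O)COC(=O)C2=CC=C(C(C)C)C[C@@H]3[C@H](C)CC[C@H]23)[C@H]1CC=O
F2 | step 10 | tert-butyl [(1R,2R,3R)-2-(hydroxymethyl)-3-methylcyclopentyl]acetate | C[C@@H]1CC[C@H](CC(=O)OC(C)(C)C)[C@@H]1CO
F3 | step 10 | tert-butyl [(1R,2R,3R)-2-(iodomethyl)-3-methylcyclopentyl]acetate | C[C@@H]1CC[C@H](CC(=O)OC(C)(C)C)[C@@H]1CI
F4 | step 10 | tert-butyl {3-methyl-2-[(2E)-4-oxo-2-(propan-2-yl)but-2-en-1-yl]cyclopentyl}acetate (ring all-cis as in 8) | C[C@@H]1CC[C@H](CC(=O)OC(C)(C)C)[C@@H]1C/C(C(C)C)=C\C=O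
F5 | step 10 | tert-butyl {3-methyl-2-[(2E)-2-(propan-2-yl)penta-2,4-dien-1-yl]cyclopentyl}acetate (ring all-cis as in 8) | C[C@@H]1CC[C@H](CC(=O)OC(C)(C)C)[C@@H]1C/C(C(C)C)=C\C=C
F6 | step 10 | tert-butyl 2-{3-methyl-2-[(2E)-2-(propan-2-yl)penta-2,4-dien-1-yl]cyclopentyl}prop-2-enoate (ring all-cis as in 8) | C[C@@H]1CC[C@H](C(=C)C(=O)OC(C)(C)C)[C@@H]1C/C(C(C)C)=C\C=C
F0 | step 18 | none | none
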